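**Strategy.** The route rests on disconnecting the C1'–O and C4'–O bonds of the ring as a peroxide bridge across a cyclohexa-1,3-diene. The target's cyclohexenone ring carries the C1' hydroxyl and the C4' ketone in a 1,4-relation across the C2'=C3' double bond, and C1' adjoins the quaternary C6'. One singlet-oxygen [4+2] cycloaddition therefore installs both oxygens, places the alkene and fixes C1' relative to C6'. Its precursor is the complete tetraene: a C1'=C2'–C3'=C4' ring diene bearing the (2Z,4E)-dienoate at C1' and methyl plus HMG-oxymethyl at C6', with both carboxyls masked as 2-(trimethylsilyl)ethyl esters and the HMG hydroxyl as a triethylsilyl ether.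

Key step: step 18

Remarks. Ring atoms are numbered C1' (carbinol carbon) to C6' (quaternary carbon); chain atoms run from C1 (carboxyl) to C5. The CIP descriptors of C6' and of the HMG carbon change along the route only because substituent priorities change; no centre is inverted. The lactone carbonyl of (R)-mevalonolactone ends as the ester to the ring CH2O group.
Assumption: the (R,R)-ligand of step 4 is taken to give (S)-7; should a trial show the opposite sense, the (S,S)-ligand is used and nothing else changes.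

**Ring fragment**

Step 1
Reactants: 1 2,6-dimethylcyclohexanone
Product: 2 2-chloro-2,6-dimethylcyclohexanone (racemic diastereomer mixture)
Conditions: SO2Cl2, CH2Cl2, 0 °C → rt
Reagents that add atoms: sulfuryl chloride, O=S(=O)(Cl)Cl
Why: Electrophilic α-chlorination of the ketone through its more substituted enol puts chlorine on a methyl-bearing α-carbon, and because both α-carbons are equivalent only one constitution can result.

Step 2
Reactants: 2 2-chloro-2,6-dimethylcyclohexanone
Product: 3 2,6-dimethylcyclohex-2-en-1-one (racemic)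
Conditions: Li2CO3, LiBr, DMF, 120 °C
Reagents that add atoms: none
Why: Dehydrohalogenation (E2 elimination) of the tertiary α-chloro ketone under equilibrating halide/carbonate conditions should give the conjugated endocyclic enone, the more stable alkene.

Step 3
Reactants: 3 2,6-dimethylcyclohex-2-en-1-one
Product: 5 [(2,6-dimethylcyclohexa-1,5-dien-1-yl)oxy]trimethylsilane, via lithium dienolate 4 (not isolated)
Conditions: LiN(i-Pr)2, THF, −78 °C; Me3SiCl, −78 °C → rt; non-aqueous work-up
Reagents that add atoms: chlorotrimethylsilane, C[Si](C)(C)Cl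
Why: Kinetic α'-deprotonation at C6 by the hindered amide and O-silylation (silyl enol ether formation) erase the C6 stereocentre, so the asymmetric step starts from an achiral substrate.

Step 4
Reactants: 5 [(2,6-dimethylcyclohexa-1,5-dien-1-yl)oxy]trimethylsilane; 6 formaldehyde
Product: 7 (6S)-6-(hydroxymethyl)-2,6-dimethylcyclohex-2-en-1-one
Conditions: Sc(OTf)3 (10 mol%), (R,R)-6,6'-bis(1-hydroxy-2,2-dimethylpropyl)-2,2'-bipyridine (12 mol%), 37% aq. HCHO, DME, −20 °C
Reagents that add atoms: none
Why: Catalytic asymmetric Mukaiyama aldol reaction (hydroxymethylation) in which the chiral scandium–bipyridine complex binds formaldehyde and distinguishes the enantiotopic faces of the tetrasubstituted enol ether carbon, so the quaternary centre C6' is set under catalyst control and the enone returns on loss of silicon.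

Step 5
Reactants: 7 (6S)-6-(hydroxymethyl)-2,6-dimethylcyclohex-2-en-1-one
Product: 8 (6S)-2,6-dimethyl-6-{[(triethylsilyl)oxy]methyl}cyclohex-2-en-1-one
Conditions: Et3SiCl, imidazole, CH2Cl2, 0 °C
Reagents that add atoms: chlorotriethylsilane, CC[Si](CC)(CC)Cl
Why: Silyl ether formation under imidazole is mild enough to avoid retro-aldol loss of formaldehyde from the β-hydroxy ketone and masks the hydroxyl against the strong base of step 6.

Step 6
Reactants: 8 (6S)-2,6-dimethyl-6-{[(triethylsilyl)oxy]methyl}cyclohex-2-en-1-one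
Product: 10 (6S)-2,6-dimethyl-6-{[(triethylsilyl)oxy]methyl}cyclohexa-1,3-dien-1-yl trifluoromethanesulfonate, via lithium dienolate 9 (not isolated)
Conditions: LiN(i-Pr)2, THF, −78 °C; PhNTf2, −78 → 0 °C
Reagents that add atoms: N-phenylbis(trifluoromethanesulfonimide), O=S(=O)(N(c1ccccc1)S(=O)(=O)C(F)(F)F)C(F)(F)F
Why: With no α'-hydrogen left, the base removes a γ-hydrogen at C4' to give the linear dienolate, and its O-sulfonylation (enol triflate formation) gives the cyclohexa-1,3-dienyl triflate, as is known for 2,6,6-trisubstituted cyclohex-2-enones.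

Step 7
Reactants: 10 (6S)-2,6-dimethyl-6-{[(triethylsilyl)oxy]methyl}cyclohexa-1,3-dien-1-yl trifluoromethanesulfonate
Product: 11 (6S)-6-(hydroxymethyl)-2,6-dimethylcyclohexa-1,3-dien-1-yl trifluoromethanesulfonate
Conditions: PPTS (cat.), MeOH/CH2Cl2, 0 °C → rt
Reagents that add atoms: none
Why: Acid-catalysed methanolysis of the primary triethylsilyl ether (silyl ether cleavage) should free the alcohol while the dienyl triflate, inert to mild acid, stays intact.

**HMG fragment**

Step 8
Reactants: 12 (R)-mevalonolactone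
Product: 14 benzyl (3R)-3,5-dihydroxy-3-methylpentanoate, via potassium mevalonate 13 (not isolated)
Conditions: KOH (1.0 equiv), H2O, rt; evaporate; BnBr, DMF, rt
Reagents that add atoms: potassium hydroxide, [K+].[OH-]; benzyl bromide, BrCc1ccccc1
Why: Saponification of the δ-lactone followed by SN2 O-alkylation of the carboxylate masks the former lactone carbonyl as a benzyl ester and leaves the carbinol centre untouched.

Step 9
Reactants: 14 benzyl (3R)-3,5-dihydroxy-3-methylpentanoate
Product: 16 (3R)-5-(benzyloxy)-3-hydroxy-3-methyl-5-oxopentanoic acid, via aldehyde 15 (not isolated)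
Conditions: TEMPO (cat.), PhI(OAc)2 (2.2 equiv), MeCN/H2O 1:1, rt
Reagents that add atoms: water, O
Why: Oxoammonium (TEMPO) oxidation takes the primary alcohol through the aldehyde hydrate to the acid and does not touch the tertiary alcohol or the benzyl ester.

Step 10
Reactants: 16 (3R)-5-(benzyloxy)-3-hydroxy-3-methyl-5-oxopentanoic acid
Product: 17 1-benzyl 5-[2-(trimethylsilyl)ethyl] (3S)-3-hydroxy-3-methylpentanedioate
Conditions: Me3SiCH2CH2OH, EDC·HCl, DMAP (cat.), CH2Cl2, 0 °C → rt
Reagents that add atoms: 2-(trimethylsilyl)ethanol, C[Si](C)(C)CCO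
Why: Steglich esterification of the free acid with a primary alcohol tells the two carboxyl termini apart for good.

Step 11
Reactants: 17 1-benzyl 5-[2-(trimethylsilyl)ethyl] (3S)-3-hydroxy-3-methylpentanedioate
Product: 18 1-benzyl 5-[2-(trimethylsilyl)ethyl] (3S)-3-methyl-3-[(triethylsilyl)oxy]pentanedioate
Conditions: Et3SiOTf, 2,6-lutidine, CH2Cl2, −78 → 0 °C
Reagents that add atoms: triethylsilyl trifluoromethanesulfonate, CC[Si](CC)(CC)OS(=O)(=O)C(F)(F)F
Why: Silylation of the tertiary alcohol with a silyl triflate and a hindered base removes the only hydroxyl of the arm, so it can neither be acylated in step 13 nor hydrogen-bond to singlet oxygen in step 18.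

Step 12
Reactants: 18 1-benzyl 5-[2-(trimethylsilyl)ethyl] (3S)-3-methyl-3-[(triethylsilyl)oxy]pentanedioate
Product: 19 (3S)-3-methyl-5-oxo-3-[(triethylsilyl)oxy]-5-[2-(trimethylsilyl)ethoxy]pentanoic acid
Conditions: H2 (1 atm), Pd/C (10%), EtOAc, rt
Reagents that add atoms: none
Why: Hydrogenolysis of the benzyl ester frees the carboxyl that stems from the lactone carbonyl, while the silyl ether and the silylethyl ester are inert in ethyl acetate.

**Union of ring and HMG fragments**

Step 13
Reactants: 11 (6S)-6-(hydroxymethyl)-2,6-dimethylcyclohexa-1,3-dien-1-yl trifluoromethanesulfonate; 19 (3S)-3-methyl-5-oxo-3-[(triethylsilyl)oxy]-5-[2-(trimethylsilyl)ethoxy]pentanoic acid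
Product: 20 [(1S)-1,3-dimethyl-2-{[(trifluoromethyl)sulfonyl]oxy}cyclohexa-2,4-dien-1-yl]methyl 2-(trimethylsilyl)ethyl (3S)-3-methyl-3-[(triethylsilyl)oxy]pentanedioate
Conditions: EDC·HCl, DMAP, CH2Cl2, 0 °C → rt
Reagents that add atoms: none
Why: Steglich esterification of the neopentyl-type primary alcohol under mild carbodiimide activation, chosen so that the half ester is not driven to the symmetric cyclic anhydride, which would scramble its two arms.

**Side-chain fragment**

Step 14
Reactants: 21 but-2-ynoic acid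
Product: 22 (2Z)-3-iodobut-2-enoic acid
Conditions: NaI, AcOH, 110 °C
Reagents that add atoms: sodium iodide, [Na+].[I-]
Why: Hydroiodination of the ynoic acid by anti conjugate addition of iodide and a proton gives the (Z)-β-iodo acid with iodine and carboxyl cis.

Step 15
Reactants: 22 (2Z)-3-iodobut-2-enoic acid
Product: 23 2-(trimethylsilyl)ethyl (2Z)-3-iodobut-2-enoate
Conditions: Me3SiCH2CH2OH, PPh3, DIAD, THF, 0 °C → rt
Reagents that add atoms: 2-(trimethylsilyl)ethanol, C[Si](C)(C)CCO
Why: Mitsunobu esterification runs under neutral conditions without a nucleophilic catalyst, so the (Z)-β-iodoenoate cannot isomerise by addition–elimination.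

Step 16
Reactants: 23 2-(trimethylsilyl)ethyl (2Z)-3-iodobut-2-enoate; 24 (E)-1,2-bis(tributylstannyl)ethene
Product: 25 2-(trimethylsilyl)ethyl (2Z,4E)-3-methyl-5-(tributylstannyl)penta-2,4-dienoate
Conditions: 24 (2 equiv), PdCl2(MeCN)2 (5 mol%), DMF, rt, dark
Reagents that add atoms: none
Why: Stille coupling of the vinyl iodide with one end of the distannane, used in excess to suppress double coupling, proceeds with retention at both alkenes and gives the (2Z,4E)-stannyl dienoate.

**Assembly, key step and end game**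

Step 17
Reactants: 20 dienyl triflate diester; 25 2-(trimethylsilyl)ethyl (2Z,4E)-3-methyl-5-(tributylstannyl)penta-2,4-dienoate
Product: 26 2-(trimethylsilyl)ethyl (2Z,4E)-5-[(6R)-2,6-dimethyl-6-({[(3S)-3-methyl-5-oxo-3-[(triethylsilyl)oxy]-5-[2-(trimethylsilyl)ethoxy]pentanoyl]oxy}methyl)cyclohexa-1,3-dien-1-yl]-3-methylpenta-2,4-dienoate
Conditions: Pd2(dba)3 (5 mol%), AsPh3 (40 mol%), CuI (10 mol%), NMP, 45 °C, dark
Reagents that add atoms: none
Why: Stille coupling of the dienyl triflate with the vinylstannane under the weak-ligand conditions suited to hindered triflates forms the C1'–C5 bond with retention of alkene geometry, and the silylethyl esters are chosen because, unlike allyl esters, they cannot ionise on zerovalent palladium.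

Step 18
Reactants: 26 tetraene diester
Product: 27 2-(trimethylsilyl)ethyl (2Z,4E)-5-[(1R,4R,7S)-6,7-dimethyl-7-({[(3S)-3-methyl-5-oxo-3-[(triethylsilyl)oxy]-5-[2-(trimethylsilyl)ethoxy]pentanoyl]oxy}methyl)-2,3-dioxabicyclo[2.2.2]oct-5-en-1-yl]-3-methylpenta-2,4-dienoate (peroxide bridge on the face of the C6' methyl)
Conditions: O2, tetraphenylporphyrin (cat.), CH2Cl2, −40 °C, hν (>500 nm)
Reagents that add atoms: dioxygen, O=O
Why: Triplet tetraphenylporphyrin passes its energy to O2, and the singlet oxygen so formed adds to the ring diene in a concerted, suprafacial [4+2] cycloaddition, the closest known reaction type being the dye-sensitised photooxygenation of cyclohexa-1,3-dienes that bear a dienoate chain. The 1,2-dioxane ring is closed by the cycloaddition itself: the C1'–O and C4'–O bonds form in one event on the same face and bridge the carbocycle to a 2,3-dioxabicyclo[2.2.2]oct-5-ene. The ring diene is the only diene of the tetraene held s-cis and the one least deactivated by the ester, so the side-chain diene and the silyl groups should stay untouched, and light above 500 nm excites only the dye, which guards the (2Z)-geometry. C1' is set by the existing centre C6': on its way to C1' the reagent must pass one of the two C6' substituents, and the methyl group is smaller than the acyloxymethyl arm and lacks the ester lone pairs that repel the electron-rich distal oxygen, so attack is expected on the methyl face, placing the new C1'–O bond cis to the C6' methyl as in the target. C4' is tied to C1' by the bridge and is erased when it becomes the ketone in step 19. The selectivity needed is therefore π-facial, secured by the size and polarity difference between CH3 and CH2O-acyl at C6' and by the absence of any hydroxyl group that could steer oxygen to the arm face; this margin is modest and is the one real risk of the route.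

Step 19
Reactants: 27 endoperoxide
Product: 28 2-(trimethylsilyl)ethyl (2Z,4E)-5-[(1R,6S)-1-hydroxy-2,6-dimethyl-6-({[(3S)-3-methyl-5-oxo-3-[(triethylsilyl)oxy]-5-[2-(trimethylsilyl)ethoxy]pentanoyl]oxy}methyl)-4-oxocyclohex-2-en-1-yl]-3-methylpenta-2,4-dienoate
Conditions: Et3N, CH2Cl2, 0 °C → rt
Reagents that add atoms: none
Why: Kornblum–DeLaMare rearrangement, in which the amine removes the C4' hydrogen and the O–O bond breaks to give the C4' ketone and the C1' tertiary alcohol with C1' and C6' untouched, while the acylated CH2O group cannot add to the new enone.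

Step 20
Reactants: 28 protected hydroxy enone
Product: 29 (2Z,4E)-5-[(1R,6S)-6-({[(3R)-4-carboxy-3-hydroxy-3-methylbutanoyl]oxy}methyl)-1-hydroxy-2,6-dimethyl-4-oxocyclohex-2-en-1-yl]-3-methylpenta-2,4-dienoic acid (CNP0183058.1)
Conditions: TASF (6 equiv), DMF, 0 °C → rt; dilute aq. HCl to pH 3
Reagents that add atoms: none
Why: Fluoride-induced fragmentation of the two 2-(trimethylsilyl)ethyl esters (loss of ethene and fluorosilane) and Si–O cleavage of the silyl ether should unmask both acids and the tertiary alcohol without any acyl–oxygen cleavage, so the HMG ester link and the (2Z)-geometry persist.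

**Compound list**

1 | 2,6-dimethylcyclohexanone (cis/trans mixture) | CC1CCCC(C)C1=O | starting material
2 | 2-chloro-2,6-dimethylcyclohexanone (racemic, diastereomer mixture) | CC1CCCC(C)(Cl)C1=O | intermediate
3 | 2,6-dimethylcyclohex-2-en-1-one (racemic) | CC1=CCCC(C)C1=O | intermediate
4 | lithium 2,6-dimethylcyclohexa-1,5-dien-1-olate | [Li+].[O-]C1=C(C)CCC=C1C | intermediate (not isolated)
5 | [(2,6-dimethylcyclohexa-1,5-dien-1-yl)oxy]trimethylsilane | C[Si](C)(C)OC1=C(C)CCC=C1C | intermediate
6 | formaldehyde | C=O | starting material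
7 | (6S)-6-(hydroxymethyl)-2,6-dimethylcyclohex-2-en-1-one | CC1=CCC[C@@](C)(CO)C1=O | intermediate
8 | (6S)-2,6-dimethyl-6-{[(triethylsilyl)oxy]methyl}cyclohex-2-en-1-one | CC1=CCC[C@@](C)(CO[Si](CC)(CC)CC)C1=O | intermediate
9 | lithium (6S)-2,6-dimethyl-6-{[(triethylsilyl)oxy]methyl}cyclohexa-1,3-dien-1-olate | [Li+].[O-]C1=C(C)C=CC[C@@]1(C)CO[Si](CC)(CC)CC | intermediate (not isolated)
10 | (6S)-2,6-dimethyl-6-{[(triethylsilyl)oxy]methyl}cyclohexa-1,3-dien-1-yl trifluoromethanesulfonate | CC1=C(OS(=O)(=O)C(F)(F)F)[C@](C)(CO[Si](CC)(CC)CC)CC=C1 | intermediate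
11 | (6S)-6-(hydroxymethyl)-2,6-dimethylcyclohexa-1,3-dien-1-yl trifluoromethanesulfonate | CC1=C(OS(=O)(=O)C(F)(F)F)[C@](C)(CO)CC=C1 | intermediate
12 | (R)-mevalonolactone, (4R)-4-hydroxy-4-methyloxan-2-one | O=C1C[C@](C)(O)CCO1 | starting material
13 | potassium (3R)-3,5-dihydroxy-3-methylpentanoate | [K+].[O-]C(=O)C[C@](C)(O)CCO | intermediate (not isolated)
14 | benzyl (3R)-3,5-dihydroxy-3-methylpentanoate | O=C(OCc1ccccc1)C[C@](C)(O)CCO | intermediate
15 | benzyl (3R)-3-hydroxy-3-methyl-5-oxopentanoate | O=C(OCc1ccccc1)C[C@](C)(O)CC=O | intermediate (not isolated)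
16 | (3R)-5-(benzyloxy)-3-hydroxy-3-methyl-5-oxopentanoic acid | O=C(OCc1ccccc1)C[C@](C)(O)CC(=O)O | intermediate
17 | 1-benzyl 5-[2-(trimethylsilyl)ethyl] (3S)-3-hydroxy-3-methylpentanedioate | O=C(OCc1ccccc1)C[C@](C)(O)CC(=O)OCC[Si](C)(C)C | intermediate
18 | 1-benzyl 5-[2-(trimethylsilyl)ethyl] (3S)-3-methyl-3-[(triethylsilyl)oxy]pentanedioate | O=C(OCc1ccccc1)C[C@](C)(O[Si](CC)(CC)CC)CC(=O)OCC[Si](C)(C)C | intermediate
19 | (3S)-3-methyl-5-oxo-3-[(triethylsilyl)oxy]-5-[2-(trimethylsilyl)ethoxy]pentanoic acid | OC(=O)C[C@](C)(O[Si](CC)(CC)CC)CC(=O)OCC[Si](C)(C)C | intermediate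
20 | [(1S)-1,3-dimethyl-2-{[(trifluoromethyl)sulfonyl]oxy}cyclohexa-2,4-dien-1-yl]methyl 2-(trimethylsilyl)ethyl (3S)-3-methyl-3-[(triethylsilyl)oxy]pentanedioate | CC1=C(OS(=O)(=O)C(F)(F)F)[C@](C)(COC(=O)C[C@](C)(O[Si](CC)(CC)CC)CC(=O)OCC[Si](C)(C)C)CC=C1 | intermediate
21 | but-2-ynoic acid | CC#CC(=O)O | starting material
22 | (2Z)-3-iodobut-2-enoic acid | C/C(I)=C/C(=O)O | intermediate
23 | 2-(trimethylsilyl)ethyl (2Z)-3-iodobut-2-enoate | C/C(I)=C/C(=O)OCC[Si](C)(C)C | intermediate
24 | (E)-1,2-bis(tributylstannyl)ethene | CCCC[Sn](CCCC)(CCCC)/C=C/[Sn](CCCC)(CCCC)CCCC | starting material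
25 | 2-(trimethylsilyl)ethyl (2Z,4E)-3-methyl-5-(tributylstannyl)penta-2,4-dienoate | CCCC[Sn](CCCC)(CCCC)/C=C/C(C)=C\C(=O)OCC[Si](C)(C)C | intermediate
26 | 2-(trimethylsilyl)ethyl (2Z,4E)-5-[(6R)-2,6-dimethyl-6-({[(3S)-3-methyl-5-oxo-3-[(triethylsilyl)oxy]-5-[2-(trimethylsilyl)ethoxy]pentanoyl]oxy}methyl)cyclohexa-1,3-dien-1-yl]-3-methylpenta-2,4-dienoate (key-step precursor) | CC1=C(/C=C/C(C)=C\C(=O)OCC[Si](C)(C)C)[C@](C)(COC(=O)C[C@](C)(O[Si](CC)(CC)CC)CC(=O)OCC[Si](C)(C)C)CC=C1 | intermediate
27 | 2-(trimethylsilyl)ethyl (2Z,4E)-5-[(1R,4R,7S)-6,7-dimethyl-7-({[(3S)-3-methyl-5-oxo-3-[(triethylsilyl)oxy]-5-[2-(trimethylsilyl)ethoxy]pentanoyl]oxy}methyl)-2,3-dioxabicyclo[2.2.2]oct-5-en-1-yl]-3-methylpenta-2,4-dienoate (key-step product) | CC1=C[C@H]2C[C@@](C)(COC(=O)C[C@](C)(O[Si](CC)(CC)CC)CC(=O)OCC[Si](C)(C)C)[C@]1(/C=C/C(C)=C\C(=O)OCC[Si](C)(C)C)OO2 | intermediate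
28 | 2-(trimethylsilyl)ethyl (2Z,4E)-5-[(1R,6S)-1-hydroxy-2,6-dimethyl-6-({[(3S)-3-methyl-5-oxo-3-[(triethylsilyl)oxy]-5-[2-(trimethylsilyl)ethoxy]pentanoyl]oxy}methyl)-4-oxocyclohex-2-en-1-yl]-3-methylpenta-2,4-dienoate | CC1=CC(=O)C[C@@](C)(COC(=O)C[C@](C)(O[Si](CC)(CC)CC)CC(=O)OCC[Si](C)(C)C)[C@@]1(O)/C=C/C(C)=C\C(=O)OCC[Si](C)(C)C | intermediate
29 | (2Z,4E)-5-[(1R,6S)-6-({[(3R)-4-carboxy-3-hydroxy-3-methylbutanoyl]oxy}methyl)-1-hydroxy-2,6-dimethyl-4-oxocyclohex-2-en-1-yl]-3-methylpenta-2,4-dienoic acid | CC1=CC(=O)C[C@@](C)(COC(=O)C[C@](C)(O)CC(=O)O)[C@@]1(O)/C=C/C(C)=C\C(=O)O | target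

**Step count and risks**

Total step count: 20. Longest linear sequence: 12 steps (steps 1–7, 13, 17–20).

Steps most likely to fail:

1. Step 18, poor facial selectivity of the cycloaddition. The methyl and acyloxymethyl groups at C6' may not differ enough, so that oxygen adds to both faces. The fallback moves the cycloaddition ahead of the HMG acylation and lets a bulky silyl ether, sitting directly on the CH2O carbon, screen the arm face. It sets out from 11. Silylation (t-BuPh2SiCl, imidazole, DMF) should give the silyl ether triflate F1. Stille coupling with 25 under the conditions of step 17 should give the silyloxymethyl tetraene F2. Photooxygenation as in step 18 should give the silyl-protected endoperoxide F3. Buffered HF·pyridine (THF/pyridine, 0 °C → rt) should then free the hydroxy endoperoxide F4 while the peroxide bridge is still closed, so no enone is present for the alcohol to add to. Esterification with 19 (EDC·HCl, catalytic DMAP, 0 °C) comes back to the route at 27.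

2. Step 4, insufficient enantioselectivity in forming the quaternary centre on an enol ether of this type. The fallback replaces asymmetric catalysis by enzymatic kinetic resolution. It sets out from 5. Achiral Yb(OTf)3 with aqueous formaldehyde (THF, rt) should give the racemic hydroxymethyl enone F5. Transesterification with vinyl acetate under a lipase (Burkholderia cepacia lipase, t-BuOMe, rt), the enzyme being chosen by screening so that the (R)-alcohol reacts faster, is run past half conversion. The (R)-acetate F6 is removed by chromatography, and the unreacted (S)-alcohol is 7, where the route is rejoined.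

3. Step 17, slow transmetalation of the long stannane to the crowded dienyl–palladium intermediate, with loss of the triflate by competing decomposition. The fallback builds the side chain in two couplings, the small distannane first. It sets out from 20. Stille coupling with an excess of 24 (Pd2(dba)3, AsPh3, NMP, 45 °C) should give the ring vinylstannane F7. A second Stille coupling with iodide 23 (PdCl2(MeCN)2, DMF, rt) then forms the C3–C4 bond and comes back to the route at 26.

**Further compounds**

F1 | step 18 | (6S)-6-{[(tert-butyldiphenylsilyl)oxy]methyl}-2,6-dimethylcyclohexa-1,3-dien-1-yl trifluoromethanesulfonate | CC1=C(OS(=O)(=O)C(F)(F)F)[C@](C)(CO[Si](c2ccccc2)(c2ccccc2)C(C)(C)C)CC=C1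
F2 | step 18 | 2-(trimethylsilyl)ethyl (2Z,4E)-5-[(6R)-6-{[(tert-butyldiphenylsilyl)oxy]methyl}-2,6-dimethylcyclohexa-1,3-dien-1-yl]-3-methylpenta-2,4-dienoate | CC1=C(/C=C/C(C)=C\C(=O)OCC[Si](C)(C)C)[C@](C)(CO[Si](c2ccccc2)(c2ccccc2)C(C)(C)C)CC=C1
F3 | step 18 | 2-(trimethylsilyl)ethyl (2Z,4E)-5-[(1R,4R,7S)-7-{[(tert-butyldiphenylsilyl)oxy]methyl}-6,7-dimethyl-2,3-dioxabicyclo[2.2.2]oct-5-en-1-yl]-3-methylpenta-2,4-dienoate | CC1=C[C@H]2C[C@@](C)(CO[Si](c3ccccc3)(c3ccccc3)C(C)(C)C)[C@]1(/C=C/C(C)=C\C(=O)OCC[Si](C)(C)C)OO2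
F4 | step 18 | 2-(trimethylsilyl)ethyl (2Z,4E)-5-[(1R,4R,7S)-7-(hydroxymethyl)-6,7-dimethyl-2,3-dioxabicyclo[2.2.2]oct-5-en-1-yl]-3-methylpenta-2,4-dienoate | CC1=C[C@H]2C[C@@](C)(CO)[C@]1(/C=C/C(C)=C\C(=O)OCC[Si](C)(C)C)OO2
F5 | step 4 | racemic 6-(hydroxymethyl)-2,6-dimethylcyclohex-2-en-1-one | CC1=CCCC(C)(CO)C1=O
F6 | step 4 | [(1R)-1,3-dimethyl-2-oxocyclohex-3-en-1-yl]methyl acetate | CC1=CCC[C@](C)(COC(C)=O)C1=O
F7 | step 17 | [(1R)-1,3-dimethyl-2-[(E)-2-(tributylstannyl)ethenyl]cyclohexa-2,4-dien-1-yl]methyl 2-(trimethylsilyl)ethyl (3S)-3-methyl-3-[(triethylsilyl)oxy]pentanedioate | CC1=C(/C=C/[Sn](CCCC)(CCCC)CCCC)[C@](C)(COC(=O)C[C@](C)(O[Si](CC)(CC)CC)CC(=O)OCC[Si](C)(C)C)CC=C1
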